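**Plan**
- Retrosynthesis: after removal of all benzyl-type groups, both ester C–O bonds at C4 and C5 are cut at once. The two acyloxy oxygens sit trans on the adjacent carbons C4 and C5 of the one cyclohexane ring, beside the C3 oxygen, which is the retron of an iodine/silver-carboxylate anti addition of two vanillate units to a C4=C5 cyclohexene.
- The cyclohexene is cut at C4=C5 (ring-closing metathesis) to a 1,7-diene, then at C1–C6 (allylation) and C1–O1 (hydroxylation), back to a γ-vinyl-γ-butyrolactone whose ring oxygen is O3.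
- Forward: chiral-pool lactone → vinyl group → O1 → allyl at C1 → lactone opened and benzylated → the only carbocycle closes by metathesis → both vanillates added in one operation → one hydrogenolysis.
- Stereochemistry: C3 comes from the (R)-lactone; C1 from enolate allylation trans to the γ-vinyl group; C4 and C5 from the anti addition, steered by the C3 ether and the cis-1,3 oxygens O1/O3.

Key step: step 11

Remark: positions carry quinic acid numbers (C1 bears the carboxyl group, C3 the free hydroxyl, C4 and C5 the esters); α is the ring face of O1, O3 and O4, β the face of the C1 carboxyl group and O5; the α-hydroxy and α-benzyloxy lactones of steps 3 and 4 may be carried as epimer mixtures at the lactone α-carbon, because that centre is planarised again in step 5.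

Step 1
Reactants: 1 (R)-5-(hydroxymethyl)dihydrofuran-2(3H)-one
Product: 2 (R)-5-oxotetrahydrofuran-2-carbaldehyde
Conditions: Dess–Martin periodinane, CH2Cl2, 0 °C to rt
Reagents that add atoms: none
Why: Dess–Martin oxidation takes the primary alcohol to the aldehyde under neutral conditions, so the lactone and the adjacent stereocentre (the future C3) should stay intact.

Step 2
Reactants: 2 (R)-5-oxotetrahydrofuran-2-carbaldehyde
Product: 3 (R)-5-vinyldihydrofuran-2(3H)-one
Conditions: Ph3PCH3Br, KN(SiMe3)2, THF, −78 to 0 °C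
Reagents that add atoms: methyltriphenylphosphonium bromide, C[P+](c1ccccc1)(c1ccccc1)c1ccccc1.[Br-]
Why: Wittig methylenation with the non-stabilised ylide at low temperature should be faster than enolisation of the aldehyde or attack on the lactone, so the γ-stereocentre is kept.

Step 3
Reactants: 3 (R)-5-vinyldihydrofuran-2(3H)-one
Product: 4 (3S,5R)-3-hydroxy-5-vinyldihydrofuran-2(3H)-one
Conditions: NaN(SiMe3)2, THF, −78 °C; 3-phenyl-2-(phenylsulfonyl)oxaziridine, −78 °C; AcOH quench
Reagents that add atoms: 3-phenyl-2-(phenylsulfonyl)oxaziridine, O=S(=O)(c1ccccc1)N1OC1c1ccccc1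
Why: Davis oxidation of the sodium lactone enolate installs the future O1, entering mainly trans to the vinyl group, although the configuration of this centre is immaterial because it is re-enolised in step 5.

Step 4
Reactants: 4 (3S,5R)-3-hydroxy-5-vinyldihydrofuran-2(3H)-one
Product: 5 (3S,5R)-3-(benzyloxy)-5-vinyldihydrofuran-2(3H)-one
Conditions: BnBr, Ag2O, CH2Cl2, rt, dark
Reagents that add atoms: benzyl bromide, BrCc1ccccc1
Why: Silver-oxide-mediated Williamson benzylation etherifies the α-hydroxy lactone without a strong base, so the lactone is not opened or eliminated.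

Step 5
Reactants: 5 (3S,5R)-3-(benzyloxy)-5-vinyldihydrofuran-2(3H)-one
Product: 6 (3R,5R)-3-(benzyloxy)-3-(prop-2-en-1-yl)-5-vinyldihydrofuran-2(3H)-one
Conditions: LiN(iPr)2, THF–DMPU, −78 °C; allyl bromide, −78 to −40 °C
Reagents that add atoms: allyl bromide, C=CCBr
Why: Alkylation of the α-benzyloxy lactone enolate should take allyl bromide on the face opposite the γ-vinyl group (1,3-induction in γ-butyrolactone enolates), which sets the quaternary C1 with O1 cis and the allyl group trans to the vinyl group.

Step 6
Reactants: 6 (3R,5R)-3-(benzyloxy)-3-(prop-2-en-1-yl)-5-vinyldihydrofuran-2(3H)-one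
Product: 8 (2R,4R)-2,4-bis(benzyloxy)-2-(prop-2-en-1-yl)hex-5-enoic acid, via potassium hydroxy carboxylate 7 (not isolated)
Conditions: KOH (powdered), BnBr, toluene, 110 °C; then KOH, MeOH–H2O, 60 °C; then HCl (aq) to pH 2
Reagents that add atoms: potassium hydroxide, [K+].[OH-]; benzyl bromide, BrCc1ccccc1
Why: Saponification of the γ-lactone followed by Williamson etherification of the freed secondary alkoxide (the classical KOH/benzyl bromide opening of γ-lactones) traps the hydroxy acid as its benzyl ether, so it cannot relactonise on acidification and no stereocentre is touched.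

Step 7
Reactants: 8 (2R,4R)-2,4-bis(benzyloxy)-2-(prop-2-en-1-yl)hex-5-enoic acid
Product: 9 benzyl (2R,4R)-2,4-bis(benzyloxy)-2-(prop-2-en-1-yl)hex-5-enoate
Conditions: BnBr, Cs2CO3, DMF, rt
Reagents that add atoms: benzyl bromide, BrCc1ccccc1
Why: O-Alkylation of the caesium carboxylate with benzyl bromide in DMF is a standard esterification of hindered acids and leaves the ethers and alkenes alone.

Step 8
Reactants: 9 benzyl (2R,4R)-2,4-bis(benzyloxy)-2-(prop-2-en-1-yl)hex-5-enoate
Product: 10 benzyl (1R,3R)-1,3-bis(benzyloxy)cyclohex-4-ene-1-carboxylate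
Conditions: second-generation Grubbs catalyst RuCl2(=CHPh)(PCy3)(H2IMes) (5 mol %), CH2Cl2, 40 °C
Reagents that add atoms: none
Why: Ring-closing metathesis of the 1,7-diene (vinyl on C3, allyl on C1) closes the six-membered ring at C4=C5 with loss of ethene, and ethers and the ester are inert to the ruthenium carbene.

Step 9
Reactants: 11 vanillic acid
Product: 12 4-{[(benzyloxy)carbonyl]oxy}-3-methoxybenzoic acid
Conditions: BnOCOCl, NaOH, H2O–THF, 0 °C; then HCl (aq)
Reagents that add atoms: benzyl chloroformate, O=C(Cl)OCc1ccccc1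
Why: Under Schotten–Baumann conditions the phenoxide is far more nucleophilic than the carboxylate towards the chloroformate, giving the aryl benzyl carbonate, which deactivates the arene and is later removed by hydrogenolysis.

Step 10
Reactants: 12 4-{[(benzyloxy)carbonyl]oxy}-3-methoxybenzoic acid
Product: 13 silver 4-{[(benzyloxy)carbonyl]oxy}-3-methoxybenzoate
Conditions: NaHCO3, H2O–MeCN; AgNO3, rt, dark; dried in vacuo over P2O5
Reagents that add atoms: silver nitrate, [Ag+].[O-][N+](=O)[O-]
Why: Salt metathesis of the sodium carboxylate with AgNO3 precipitates the silver carboxylate that serves as nucleophile and halide scavenger in the Prévost reaction.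

Step 11
Reactants: 10 benzyl (1R,3R)-1,3-bis(benzyloxy)cyclohex-4-ene-1-carboxylate; 13 silver 4-{[(benzyloxy)carbonyl]oxy}-3-methoxybenzoate (2.2 equiv)
Product: 16 benzyl (1S,3R,4R,5R)-1,3-bis(benzyloxy)-4,5-bis({4-[(benzyloxycarbonyl)oxy]-3-methoxybenzoyl}oxy)cyclohexane-1-carboxylate, via trans-iodo ester 14 (not isolated), via dioxolanylium ion 15 (not isolated)
Conditions: I2 (1.05 equiv), PhH, 4 Å molecular sieves, dark, rt then 80 °C
Reagents that add atoms: none
Why: This is a Prévost reaction (the known iodine/silver benzoate trans-dibenzoyloxylation of cyclohexenes, run here with silver carboxylate 13): the aroyl hypoiodite from I2 and 13 iodinates C4=C5 reversibly, the iodonium ion on the face anti to the allylic C3 benzyloxy group is opened anti by vanillate at C5, the alkene carbon remote from the electron-withdrawing C3–O bond, to give iodo ester 14, and silver-assisted displacement of iodide at C4 by the neighbouring ester carbonyl gives the cis-fused 2-aryl-1,3-dioxolan-2-ylium ion 15 on the O3 (α) face. A second vanillate opens 15 by SN2 attack at C5 from the β face, so no ring is closed in the product and the two new C–O bonds come from two separate carboxylates. C4 is set by the intramolecular displacement (O4 cis to O3) and C5 by the final inversion (O5 trans to O4 and cis to the C1 ester). The step needs the acyloxonium ion on the α face and its opening at C5 rather than C4: the allylic ether steers iodine anti and deactivates C4 inductively, and only attack at C5 passes from the half-chair with the cis-1,3 oxygens O1 and O3 pseudo-equatorial to a trans-diaxial chair, whereas attack at C4 would force O1, O3 and O5 to be axial on one face. The same diaxial preference should turn an acyloxonium ion formed on the β face into the same diester by attack at C4, so the outcome does not rest on the first facial choice alone. The aryl carbonate keeps the anisole ring from being iodinated, and the ethers at O1 and O3 and the ester at C1 are much weaker nucleophiles than the silver carboxylate.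

Step 12
Reactants: 16 benzyl (1S,3R,4R,5R)-1,3-bis(benzyloxy)-4,5-bis({4-[(benzyloxycarbonyl)oxy]-3-methoxybenzoyl}oxy)cyclohexane-1-carboxylate
Product: 17 Burkinabin C
Conditions: H2 (1 atm), Pd(OH)2/C, THF–MeOH, rt
Reagents that add atoms: none
Why: Heterogeneous hydrogenolysis should cleave the benzyl ester, both benzyl ethers and both aryl benzyl carbonates (the latter with loss of CO2) in one neutral operation that leaves the vanilloyl esters and all four stereocentres untouched.

**Compound list**
1 | (R)-5-(hydroxymethyl)dihydrofuran-2(3H)-one | O=C1O[C@@H](CO)CC1 | starting material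
2 | (R)-5-oxotetrahydrofuran-2-carbaldehyde | O=C1O[C@@H](C=O)CC1 | intermediate
3 | (R)-5-vinyldihydrofuran-2(3H)-one | O=C1O[C@@H](C=C)CC1 | intermediate
4 | (3S,5R)-3-hydroxy-5-vinyldihydrofuran-2(3H)-one (hydroxyl trans to vinyl) | O=C1O[C@@H](C=C)C[C@@H]1O | intermediate
5 | (3S,5R)-3-(benzyloxy)-5-vinyldihydrofuran-2(3H)-one | O=C1O[C@@H](C=C)C[C@@H]1OCc1ccccc1 | intermediate
6 | (3R,5R)-3-(benzyloxy)-3-(prop-2-en-1-yl)-5-vinyldihydrofuran-2(3H)-one (allyl trans to vinyl) | O=C1O[C@@H](C=C)C[C@]1(OCc1ccccc1)CC=C | intermediate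
7 | potassium (2R,4R)-2-(benzyloxy)-4-hydroxy-2-(prop-2-en-1-yl)hex-5-enoate | O[C@@H](C=C)C[C@@](OCc1ccccc1)(C(=O)[O-])CC=C.[K+] | intermediate
8 | (2R,4R)-2,4-bis(benzyloxy)-2-(prop-2-en-1-yl)hex-5-enoic acid | c1ccccc1CO[C@@H](C=C)C[C@@](OCc1ccccc1)(C(=O)O)CC=C | intermediate
9 | benzyl (2R,4R)-2,4-bis(benzyloxy)-2-(prop-2-en-1-yl)hex-5-enoate | c1ccccc1CO[C@@H](C=C)C[C@@](OCc1ccccc1)(C(=O)OCc1ccccc1)CC=C | intermediate
10 | benzyl (1R,3R)-1,3-bis(benzyloxy)cyclohex-4-ene-1-carboxylate (O1 and O3 cis) | c1ccccc1CO[C@@H]1C[C@@](OCc2ccccc2)(C(=O)OCc2ccccc2)CC=C1 | intermediate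
11 | vanillic acid | COc1cc(C(=O)O)ccc1O | starting material
12 | 4-{[(benzyloxy)carbonyl]oxy}-3-methoxybenzoic acid | COc1cc(C(=O)O)ccc1OC(=O)OCc1ccccc1 | intermediate
13 | silver 4-{[(benzyloxy)carbonyl]oxy}-3-methoxybenzoate | COc1cc(C(=O)[O-])ccc1OC(=O)OCc1ccccc1.[Ag+] | intermediate
14 | benzyl (1S,3R,4S,5S)-1,3-bis(benzyloxy)-5-({4-[(benzyloxycarbonyl)oxy]-3-methoxybenzoyl}oxy)-4-iodocyclohexane-1-carboxylate (iodine β, acyloxy α) | I[C@H]1[C@H](OCc2ccccc2)C[C@@](OCc2ccccc2)(C(=O)OCc2ccccc2)C[C@@H]1OC(=O)c1ccc(OC(=O)OCc2ccccc2)c(OC)c1 | intermediate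
15 | 2-aryl-1,3-dioxolan-2-ylium ion cis-fused at C4/C5 on the α face (aryl = 4-[(benzyloxycarbonyl)oxy]-3-methoxyphenyl; counter-ion the carboxylate of 13) | COc1cc(C2=[O+][C@H]3C[C@](OCc4ccccc4)(C(=O)OCc4ccccc4)C[C@@H](OCc4ccccc4)[C@H]3O2)ccc1OC(=O)OCc1ccccc1 | intermediate
16 | benzyl (1S,3R,4R,5R)-1,3-bis(benzyloxy)-4,5-bis({4-[(benzyloxycarbonyl)oxy]-3-methoxybenzoyl}oxy)cyclohexane-1-carboxylate (quinic acid configuration) | COc1cc(C(=O)O[C@@H]2[C@H](OCc3ccccc3)C[C@@](OCc3ccccc3)(C(=O)OCc3ccccc3)C[C@H]2OC(=O)c2ccc(OC(=O)OCc3ccccc3)c(OC)c2)ccc1OC(=O)OCc1ccccc1 | intermediate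
17 | Burkinabin C, (1S,3R,4R,5R)-1,3-dihydroxy-4,5-bis[(4-hydroxy-3-methoxybenzoyl)oxy]cyclohexane-1-carboxylic acid | COc1cc(C(=O)O[C@@H]2[C@H](O)C[C@@](O)(C(=O)O)C[C@H]2OC(=O)c2ccc(O)c(OC)c2)ccc1O | target

**Step count and risks**
Total steps: 12. Longest linear sequence: 10 (steps 1–8, 11, 12).

Steps most likely to fail:

1. Step 11. The openings of the iodonium and acyloxonium ions may not follow the conformational bias, which would give the 4,5-bis-epimeric trans-diester. The axial C1 ester carbonyl may also capture a cationic intermediate with loss of its benzyl group (iodolactonisation). The fallback sets out from 10 and returns at 16. Osmylation (OsO4 cat., N-methylmorpholine N-oxide) should add syn across C4=C5 on the face anti to the allylic C3 ether and give benzyl 1,3-di-O-benzyl-4-epi-quinate F1, a β-face cis-diol in which C5 is already correct. Carbodiimide esterification with acid 12 at the less hindered 5-OH, which has only one oxygenated neighbour, would give benzyl 1,3-di-O-benzyl-5-O-{4-[(benzyloxycarbonyl)oxy]-3-methoxybenzoyl}-4-epi-quinate F2. A Mitsunobu reaction of the remaining 4-OH with a second equivalent of 12 (PPh3, diisopropyl azodicarboxylate) then installs the C4 ester with inversion and gives 16. Facial control then rests on osmylation and an SN2 inversion instead of halonium chemistry.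

2. Step 5. The small γ-vinyl group may discriminate the enolate faces poorly, so that allyl bromide also enters cis and both C1 epimers form. The fallback sets out from 1 and returns at 6; it moves the alkylation to a lactone with a much larger γ-substituent and introduces the vinyl group afterwards. Tritylation (TrCl, pyridine) gives (R)-5-[(trityloxy)methyl]dihydrofuran-2(3H)-one F3. Hydroxylation as in step 3 gives (3S,5R)-3-hydroxy-5-[(trityloxy)methyl]dihydrofuran-2(3H)-one F4, and benzylation as in step 4 gives (3S,5R)-3-(benzyloxy)-5-[(trityloxy)methyl]dihydrofuran-2(3H)-one F5. Allylation as in step 5, now trans to the trityloxymethyl group, gives (3R,5R)-3-(benzyloxy)-3-(prop-2-en-1-yl)-5-[(trityloxy)methyl]dihydrofuran-2(3H)-one F6. Detritylation (TsOH, MeOH) gives (3R,5R)-3-(benzyloxy)-5-(hydroxymethyl)-3-(prop-2-en-1-yl)dihydrofuran-2(3H)-one F7, Dess–Martin oxidation gives (2R,4R)-4-(benzyloxy)-5-oxo-4-(prop-2-en-1-yl)tetrahydrofuran-2-carbaldehyde F8, and Wittig methylenation as in step 2 gives 6.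

3. Step 6. Etherification of the hindered secondary alkoxide may be incomplete, so that unreacted hydroxy acid relactonises to 6 on acidification, or the material may degrade in hot alkali. The fallback sets out from 6 and returns at 9; it inverts the order (ester first, ether second) so that no alkoxide is generated. Saponification with LiOH, evaporation and alkylation of the lithium carboxylate with benzyl bromide in DMF without added base should give benzyl (2R,4R)-2-(benzyloxy)-4-hydroxy-2-(prop-2-en-1-yl)hex-5-enoate F9. This is etherified at once under non-basic conditions (benzyl 2,2,2-trichloroacetimidate, catalytic TfOH, 0 °C) to give 9.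

**Further compounds**
F1 | step 11 | benzyl 1,3-di-O-benzyl-4-epi-quinate (4,5-cis-diol on the β face) | O[C@H]1[C@H](OCc2ccccc2)C[C@@](OCc2ccccc2)(C(=O)OCc2ccccc2)C[C@H]1O
F2 | step 11 | benzyl 1,3-di-O-benzyl-5-O-{4-[(benzyloxycarbonyl)oxy]-3-methoxybenzoyl}-4-epi-quinate | O[C@H]1[C@H](OCc2ccccc2)C[C@@](OCc2ccccc2)(C(=O)OCc2ccccc2)C[C@H]1OC(=O)c1ccc(OC(=O)OCc2ccccc2)c(OC)c1
F3 | step 5 | (R)-5-[(trityloxy)methyl]dihydrofuran-2(3H)-one | O=C1O[C@@H](COC(c2ccccc2)(c2ccccc2)c2ccccc2)CC1
F4 | step 5 | (3S,5R)-3-hydroxy-5-[(trityloxy)methyl]dihydrofuran-2(3H)-one | O=C1O[C@@H](COC(c2ccccc2)(c2ccccc2)c2ccccc2)C[C@@H]1O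
F5 | step 5 | (3S,5R)-3-(benzyloxy)-5-[(trityloxy)methyl]dihydrofuran-2(3H)-one | O=C1O[C@@H](COC(c2ccccc2)(c2ccccc2)c2ccccc2)C[C@@H]1OCc1ccccc1
F6 | step 5 | (3R,5R)-3-(benzyloxy)-3-(prop-2-en-1-yl)-5-[(trityloxy)methyl]dihydrofuran-2(3H)-one | O=C1O[C@@H](COC(c2ccccc2)(c2ccccc2)c2ccccc2)C[C@]1(OCc1ccccc1)CC=C
F7 | step 5 | (3R,5R)-3-(benzyloxy)-5-(hydroxymethyl)-3-(prop-2-en-1-yl)dihydrofuran-2(3H)-one | O=C1O[C@@H](CO)C[C@]1(OCc1ccccc1)CC=C
F8 | step 5 | (2R,4R)-4-(benzyloxy)-5-oxo-4-(prop-2-en-1-yl)tetrahydrofuran-2-carbaldehyde | O=C1O[C@@H](C=O)C[C@]1(OCc1ccccc1)CC=C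
F9 | step 6 | benzyl (2R,4R)-2-(benzyloxy)-4-hydroxy-2-(prop-2-en-1-yl)hex-5-enoate | O[C@@H](C=C)C[C@@](OCc1ccccc1)(C(=O)OCc1ccccc1)CC=C
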